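## The problem

Compound 15 is a flavone, a benzopyranone (rings A and C) with a phenyl ring B on C2 and a 2,3-dihydroxyphenyl ring D joined to C8 through one methylene carbon. It has no stereocenter, so the task is one of position only: ring A must carry hydroxyl groups at C5 and C7 and the benzyl group at C8, not at C6. In a 5,7-dioxygenated ring A, C6 and C8 both lie ortho and para to two oxygens and respond alike to electrophiles, and 6- and 8-substituted 5,7-dihydroxyflavones can interconvert under forcing acid by opening and reclosing the pyranone (Wessely–Moser rearrangement). Ring D is bonded through the carbon next to its catechol, a 1,2,3-pattern that must be set without isomers. Three groups are fragile: the free catechol, which air in base or any hypervalent iodine reagent oxidizes to the ortho-quinone; the doubly benzylic CH2, which is open to hydride or electron abstraction; and the 4-pyranone, which hard carbon nucleophiles attack at C2 or C4 and hot hydroxide opens. The enabling feature is that C5–H lies peri to the C4 carbonyl, so that the carbonyl oxygen, C4, C4a, C5 and a metal can close a five-membered chelate that no other hydrogen of ring A can reach. O5 can therefore be withheld to the end. While ring A carries O7 alone, C8 (ortho to O7 and next to O1) is its one clearly preferred site for electrophiles.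

## Retrosynthesis

**15 from 14.** The three aryl acetate C–O bonds are cut first. Triacetate 14 holds the complete skeleton and all six oxygens. The acetates are there only because the oxidation that precedes them needs electron-poor, non-phenolic rings. The forward step must free four phenols, one of them a catechol, without air oxidation and without opening the pyranone.

**14 from 12 (through 13).** The C5–O bond is cut, leaving the 7-acetoxy-8-benzylflavone 12. This is preferred to cutting C8–CH2 at the 5,7-dioxygenated stage, which brings back the C6/C8 ambiguity. It is also preferred to cutting C7–O, for which the molecule offers no directing group and which would remove the oxygen that steers substitution to C8. Precursor 12 descends from an intact commercial flavone. The forward reaction must oxygenate C5–H only and leave rings A and D, ring B and the diarylmethane CH2 untouched.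

**12 from 11 from 10.** This is a protecting-group exchange. Methyl ethers are needed for the organometallic and acidic steps that build the skeleton, and acetates are needed for the oxidation. One BBr3 treatment of trimethyl ether 10 should give triol 11, and acetylation gives 12. Routing the exchange through the triol costs two steps but lets each stage carry the group it tolerates best.

**10 from 9.** The benzylic C–O bond of diarylcarbinol 9 is cut. The carbinol is what an aryl-metal addition to an aldehyde delivers. Its hydroxyl sits on a carbon flanked by two ortho-oxygenated arenes, so ionization and hydride capture should be easy. The carbinol stereocenter is formed racemic and is erased here.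

**9 from 5 and 6 (through 7 and 8).** The bond between the carbinol carbon and C1'' of ring D is cut, giving 8-formyl-7-methoxyflavone 5 and veratrole 6. Veratrole 6 lithiates only next to a methoxy group, so the 1,2,3-pattern of ring D comes with the reagent. The neighbouring options are weaker. Friedel–Crafts benzylation of the flavone with a ring D benzyl electrophile gives poorer control of O- against C-alkylation. A metalated C8 of the flavone would be incompatible with its own pyranone. The forward reaction must add to the aldehyde and spare the C4 carbonyl and C2, so aryllithium 7 is converted to aryltitanium 8 before the aldehyde is added.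

**5 from 4 from 1 and 2 (through 3).** The O7 methyl ether is cut, then the C8–CHO bond, giving commercial 7-hydroxyflavone 1 and hexamethylenetetramine 2. Ortho-formylation of 7-hydroxychromones goes to C8 because of bond fixation in ring A. The methyl group caps the phenol for the organometallic step and later leaves in the same operation as the ring D methyl groups.

## Roads not taken

**Alternative 1:** Ring C is cut at C4a–C4, C4–C3 and O1–C2. The forward key step joins 2-iodo-3,5-dimethoxy-6-(2,3-dimethoxybenzyl)phenol A1, phenylacetylene A2 and one carbonyl carbon under PdCl2(PPh3)2 and a secondary amine to give 8-(2,3-dimethoxybenzyl)-5,7-dimethoxyflavone A3.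
- Merits: it is convergent, all ring A oxygens come from a phloroglucinol-type building block, no late oxidation is needed, and the position of the benzyl group relative to the pyranone is fixed by where iodine and hydroxyl sit in A1. It would probably need fewer steps than the eight of the chosen route.
- Weak points: the difficulty moves into A1, a pentasubstituted benzene. Making it requires a mono-C-benzylation of a 3,5-dioxygenated phenol and then iodination at one of two similar open positions. The C–I bond of A1 is flanked by two ortho substituents on an electron-rich ring, so oxidative addition and carbonyl insertion are slow. Direct coupling of the alkyne A2 without carbonyl insertion (leading to a benzofuran) and 5-exo closure (leading to an aurone) compete. The four methyl ethers of A3 must then be cleaved.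
- Comparison: this road is shorter and more convergent. The chosen plan sets against it that each positional decision rests on a documented bias of 7-hydroxyflavone 1 or on a directing group with only one hydrogen in reach, and that no toxic gas and no regiochemically uncertain arene halogenation are involved.

**Alternative 2:** The C3''–O bond of ring D is cut. The forward key step treats 8-(2-hydroxybenzyl)-5,7-dimethoxyflavone A4 with a pentavalent iodine oxidant. This delivers oxygen to the single free ortho carbon of the phenol and gives the ortho-quinone A5, which is reduced in the same flask to 8-(2,3-dihydroxybenzyl)-5,7-dimethoxyflavone A6.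
- Merits: ortho-selectivity is built into the mechanism, the reaction is metal-free and runs near room temperature, and ring A is already fully oxygenated.
- Weak points: this oxidation works best on phenols carrying a donor substituent, and the phenol of A4 has only an alkyl group. A5 has a doubly benzylic CH2 next to a quinone carbonyl and can tautomerize to a quinone methide. The oxidant can also attack that CH2 directly. The benzyl group must still be placed on a 5,7-dioxygenated ring A, so the C6/C8 problem remains. The two ring A methyl ethers of A6 must later be removed beside a free catechol.
- Comparison: this is also a late oxygenation, but it spends the move on ring D, whose oxidation level can simply be bought in veratrole 6. The chosen plan spends it on C5, where it removes the regiochemical problem. The milder oxidation conditions are a real advantage of this road. The chosen plan answers with acetate protection of every electron-rich ring during its harsher step.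

**Alternative 3:** Ring A is cut at C5–C6. The forward key step doubly deprotonates methyl 2-[1-(2,3-dimethoxyphenyl)-3-oxobutan-2-yl]-4-oxo-6-phenyl-4H-pyran-3-carboxylate A7 with excess LiN(iPr)2. The terminal methyl carbon attacks the ester, and tautomerization gives 8-(2,3-dimethoxybenzyl)-5,7-dihydroxyflavone A8.
- Merits: the benzyl carbon is fixed between the ketone and the pyranone before ring A exists, so there is no C6/C8 question at all. The 5,7-diol appears unprotected, and only the two ring D methyl ethers of A8 remain to be cleaved.
- Weak points: A7 is a 2,3,6-trisubstituted 4-pyranone with no short preparation, and its synthesis alone would likely exceed the length of the chosen route. The first deprotonation goes to the doubly activated CH, so the second anion must form at the methyl group and attack a hindered ester that is deactivated as part of a vinylogous carbonate. The pyranone itself invites conjugate addition and ring opening by the amide base.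
- Comparison: on regiochemistry at ring A this road is the most secure of all, and it needs no oxidation. The chosen plan sets against it step economy, a commercial flavone as starting point, and reactions that each have close precedent on flavones.

Key step: step 7

Assumption: the aryl acetates of 12 should survive CF3CO2H/(CF3CO)2O at 80 °C well enough for 14 to be isolated; any acetate/trifluoroacetate exchange is harmless because step 8 removes every acyl group.

## Route

Step 1
Reactants: 1 7-hydroxyflavone; 2 hexamethylenetetramine
Product: 4 7-hydroxy-4-oxo-2-phenyl-4H-chromene-8-carbaldehyde (8-formyl-7-hydroxyflavone), via aldimine 3 (not isolated)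
Conditions: hexamethylenetetramine, AcOH, 100 °C; then 6 M aq. HCl, 80 °C
Reagents that add atoms: water, O
Why: Duff ortho-formylation; in 7-hydroxychromones bond fixation makes C8 (ortho to the hydroxyl and adjacent to O1) the site of electrophilic attack, so the iminium ion from protonated hexamethylenetetramine should enter there. Internal hydride transfer gives the C8 aldimine 3, which aqueous acid hydrolyses to the aldehyde.

Step 2
Reactants: 4 8-formyl-7-hydroxyflavone
Product: 5 7-methoxy-4-oxo-2-phenyl-4H-chromene-8-carbaldehyde (8-formyl-7-methoxyflavone)
Conditions: MeI, K2CO3, DMF, rt
Reagents that add atoms: iodomethane, CI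
Why: Williamson ether synthesis; the phenol ortho to the formyl group is acidic enough for K2CO3, and the aldehyde and pyranone do not react with iodomethane. Methyl is chosen because it survives the organometallic and acidic steps and later leaves together with the ring D methyl groups.

Step 3
Reactants: 5 8-formyl-7-methoxyflavone; 6 1,2-dimethoxybenzene (veratrole)
Product: 9 8-[(2,3-dimethoxyphenyl)(hydroxy)methyl]-7-methoxyflavone (racemic carbinol), via 2,3-dimethoxyphenyllithium 7 (not isolated), via aryltitanium triisopropoxide 8 (not isolated)
Conditions: 6, n-BuLi, TMEDA, THF, 0 °C to rt; ClTi(OiPr)3, −78 °C; then 5, THF, −78 to 0 °C; aq. NH4Cl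
Reagents that add atoms: none
Why: Directed ortho-lithiation of veratrole can only occur next to a methoxy group and so gives the 1,2,3-pattern of ring D; transmetalation to the aryltitanium triisopropoxide gives a reagent of the class that adds to aldehydes but not to ketones or vinylogous esters, so the C4 carbonyl and C2 of the pyranone should be spared even at 0 °C, where the flavone is in solution. The carbinol stereocenter forms without control and is removed in step 4.

Step 4
Reactants: 9 racemic diarylcarbinol
Product: 10 8-(2,3-dimethoxybenzyl)-7-methoxyflavone
Conditions: Et3SiH, CF3CO2H, CH2Cl2, 0 °C to rt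
Reagents that add atoms: none
Why: Ionic hydrogenation; acid ionizes the doubly benzylic alcohol to a diarylmethyl cation stabilized by the ortho-methoxy groups of both rings, and the silane delivers hydride. The protonated flavone is a stabilized 4-hydroxybenzopyrylium ion and should not accept hydride under these conditions.

Step 5
Reactants: 10 8-(2,3-dimethoxybenzyl)-7-methoxyflavone
Product: 11 8-(2,3-dihydroxybenzyl)-7-hydroxyflavone
Conditions: BBr3 (excess), CH2Cl2, −78 °C to rt; then H2O
Reagents that add atoms: none
Why: Lewis acid cleavage of aryl methyl ethers; boron coordinates each ether oxygen and bromide removes the methyl group by SN2 attack. Demethylation of methoxyflavones with BBr3 is routine, and the diarylmethane and pyranone tolerate it.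

Step 6
Reactants: 11 8-(2,3-dihydroxybenzyl)-7-hydroxyflavone
Product: 12 7-acetoxy-8-(2,3-diacetoxybenzyl)flavone
Conditions: Ac2O, pyridine, DMAP (cat.), CH2Cl2, rt
Reagents that add atoms: acetic anhydride, CC(=O)OC(C)=O
Why: Nucleophilic catalysis of phenol acylation; three acetates turn the catechol and the ring A phenol into electron-poor aryl esters that a trivalent iodine oxidant should no longer attack.

Step 7
Reactants: 12 7-acetoxy-8-(2,3-diacetoxybenzyl)flavone
Product: 14 7-acetoxy-8-(2,3-diacetoxybenzyl)-5-hydroxyflavone, via 5-trifluoroacetate 13 (not isolated)
Conditions: [RuCl2(p-cymene)]2 (5 mol %), PhI(OCOCF3)2 (2 equiv), CF3CO2H/(CF3CO)2O, 80 °C; then H2O, rt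
Reagents that add atoms: phenyliodine bis(trifluoroacetate), O=C(O[I](OC(=O)C(F)(F)F)c1ccccc1)C(F)(F)F; trifluoroacetic acid, OC(=O)C(F)(F)F
Why: Ligand exchange in the acidic medium gives a divalent ruthenium trifluoroacetate that binds the C4 carbonyl oxygen, and carboxylate-assisted metalation of C5–H gives a five-membered ruthenacycle (Ru, O, C4, C4a, C5). The iodine reagent oxidizes this to a tetravalent ruthenium trifluoroacetate, C–O reductive elimination gives the aryl trifluoroacetate 13 and returns divalent ruthenium, and water hydrolyses 13 to the phenol 14, which is hydrogen-bonded to the carbonyl. The closest known reaction type is the ketone-directed ruthenium-catalysed ortho C–H hydroxylation of aryl ketones with this oxidant in CF3CO2H/(CF3CO)2O, which has been used at C5 of flavones and chromones. No ring is closed in the product and no stereocenter is formed; the metallacycle is transient. The step needs site selectivity, which the substrate secures because C5–H is the only ring A hydrogen in reach of the carbonyl: C6–H is meta to it, C3–H would need a four-membered metallacycle, and rings B and D have no comparable directing group. It also needs chemoselectivity, which the acetates on O7 and ring D provide by keeping those rings and the CH2 between them too electron-poor for oxidation by the iodine reagent. The anhydride traps the new oxygen, which stems from the trifluoroacetate pool shared by the iodine reagent and the solvent acid, as its trifluoroacetate until work-up, so the product phenol is not oxidized further.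

Step 8
Reactants: 14 7-acetoxy-8-(2,3-diacetoxybenzyl)-5-hydroxyflavone
Product: 15 8-(2,3-dihydroxybenzyl)-5,7-dihydroxyflavone (target)
Conditions: K2CO3, degassed MeOH, argon, 0 °C to rt; then 1 M aq. HCl
Reagents that add atoms: none
Why: Base-mediated transesterification (Zemplén-type methanolysis) of aryl acetates; phenoxides are good leaving groups, so carbonate in methanol at or below room temperature should suffice and leave the pyranone closed. Exclusion of air protects the catechol phenoxide, and acidification returns the neutral tetraphenol.

## Compound list

1 | 7-hydroxyflavone | O=c1cc(-c2ccccc2)oc2cc(O)ccc12 | starting material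
2 | hexamethylenetetramine | C1N2CN3CN1CN(C2)C3 | starting material
3 | 7-hydroxy-8-(iminomethyl)flavone (C8 aldimine of the Duff reaction, drawn as the free NH imine) | O=c1cc(-c2ccccc2)oc2c(C=N)c(O)ccc12 | intermediate
4 | 8-formyl-7-hydroxyflavone | O=Cc1c(O)ccc2c(=O)cc(-c3ccccc3)oc12 | intermediate
5 | 8-formyl-7-methoxyflavone | COc1ccc2c(=O)cc(-c3ccccc3)oc2c1C=O | intermediate
6 | 1,2-dimethoxybenzene (veratrole) | COc1ccccc1OC | starting material
7 | 2,3-dimethoxyphenyllithium | COc1cccc([Li])c1OC | intermediate
8 | (2,3-dimethoxyphenyl)titanium triisopropoxide | COc1cccc([Ti](OC(C)C)(OC(C)C)OC(C)C)c1OC | intermediate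
9 | 8-[(2,3-dimethoxyphenyl)(hydroxy)methyl]-7-methoxyflavone (racemic) | COc1ccc2c(=O)cc(-c3ccccc3)oc2c1C(O)c1cccc(OC)c1OC | intermediate
10 | 8-(2,3-dimethoxybenzyl)-7-methoxyflavone | COc1ccc2c(=O)cc(-c3ccccc3)oc2c1Cc1cccc(OC)c1OC | intermediate
11 | 8-(2,3-dihydroxybenzyl)-7-hydroxyflavone | Oc1ccc2c(=O)cc(-c3ccccc3)oc2c1Cc1cccc(O)c1O | intermediate
12 | 7-acetoxy-8-(2,3-diacetoxybenzyl)flavone | CC(=O)Oc1ccc2c(=O)cc(-c3ccccc3)oc2c1Cc1cccc(OC(C)=O)c1OC(C)=O | intermediate
13 | 7-acetoxy-8-(2,3-diacetoxybenzyl)-5-(trifluoroacetoxy)flavone | CC(=O)Oc1cc(OC(=O)C(F)(F)F)c2c(=O)cc(-c3ccccc3)oc2c1Cc1cccc(OC(C)=O)c1OC(C)=O | intermediate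
14 | 7-acetoxy-8-(2,3-diacetoxybenzyl)-5-hydroxyflavone | CC(=O)Oc1cc(O)c2c(=O)cc(-c3ccccc3)oc2c1Cc1cccc(OC(C)=O)c1OC(C)=O | intermediate
15 | 8-(2,3-dihydroxybenzyl)-5,7-dihydroxyflavone | O=c1cc(-c2ccccc2)oc2c(Cc3cccc(O)c3O)c(O)cc(O)c12 | target

## Step count and risk

Total step count: 8. Longest linear sequence: 8 steps (1 to 15); veratrole 6 enters in step 3 after metalation in the flask.

**Step 7 (key step).** Three processes could spoil it:
- oxidation of the diarylmethane CH2 or of ring D by the iodine reagent, if electron transfer outpaces the ruthenium cycle;
- a slow turnover, because the 7-acetoxy group makes ring A electron-poor;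
- weak competing direction by an acetate carbonyl, leading to metalation at C6 or on ring D.

Fallback: the C5–O bond is still made last, but through boron. Setting out from 12, ketone-directed ortho C–H borylation with [Ir(OMe)(cod)]2, P[3,5-(CF3)2C6H3]3 and B2pin2 in octane at 120 °C should give 7-acetoxy-8-(2,3-diacetoxybenzyl)-5-(4,4,5,5-tetramethyl-1,3,2-dioxaborolan-2-yl)flavone F1. Oxidation of the C–B bond with KHSO5 in aqueous acetone at 0 °C then gives the phenol, and the route is rejoined at 14. No hypervalent iodine reagent or strong acid touches the substrate in this variant.

**Step 3.** The risk is loss of chemoselectivity (attack of the aryl-metal at C4 or C2 of the pyranone) or a sluggish addition of the bulky titanium reagent to an aldehyde flanked by two ortho oxygens. Fallback: the diarylmethane bond is made by cross-coupling instead of carbonyl addition. Setting out from 5, NaBH4 in MeOH/THF at 0 °C should reduce only the aldehyde to 8-(hydroxymethyl)-7-methoxyflavone F2, and PBr3 in CH2Cl2 gives 8-(bromomethyl)-7-methoxyflavone F3. Suzuki–Miyaura coupling of F3 with purchased 2,3-dimethoxyphenylboronic acid (Pd(PPh3)4, aq. K2CO3, toluene/EtOH, 80 °C) gives the diarylmethane directly. The route is rejoined at 10 and step 4 is not needed.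

**Step 1.** The Duff reaction on hydroxyflavones tends to stop at low conversion and to lose material through over-aminomethylation and resin formation; some attack at C6 is also possible. Fallback: the formyl group is dispensed with. Setting out from 1, iodination with N-iodosuccinimide in DMF should go to the same C8 position and give 7-hydroxy-8-iodoflavone F4, and MeI/K2CO3 gives 8-iodo-7-methoxyflavone F5. Negishi coupling of F5 with (2,3-dimethoxybenzyl)zinc chloride F6, prepared in THF from purchased 2,3-dimethoxybenzyl chloride, zinc dust and LiCl, under Pd(OAc)2/SPhos gives the diarylmethane. The route is rejoined at 10 and steps 1 to 4 are bypassed.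

**Step 8.** The risk is autoxidation of the catechol phenoxide to the ortho-quinone if air enters, or base-induced opening of the pyranone, after which reclosure could scramble the 8- and 6-benzyl isomers. Fallback: the basic deprotection is avoided altogether by using acyl groups that fall off in neutral water. Setting out from 11, (CF3CO)2O in CF3CO2H at rt should convert the three phenols in the flask to 7-(trifluoroacetoxy)-8-[2,3-bis(trifluoroacetoxy)benzyl]flavone F7. Addition of [RuCl2(p-cymene)]2 and PhI(OCOCF3)2 and heating to 80 °C carries out the same carbonyl-directed C5 oxygenation and gives 5,7-bis(trifluoroacetoxy)-8-[2,3-bis(trifluoroacetoxy)benzyl]flavone F8. Stirring with aqueous methanol at rt hydrolyses all four trifluoroacetates, and the route is rejoined at 15, with steps 6 and 8 omitted.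

## Further compounds

F1 | step 7 | 7-acetoxy-8-(2,3-diacetoxybenzyl)-5-(4,4,5,5-tetramethyl-1,3,2-dioxaborolan-2-yl)flavone | CC(=O)Oc1cc(B2OC(C)(C)C(C)(C)O2)c2c(=O)cc(-c3ccccc3)oc2c1Cc1cccc(OC(C)=O)c1OC(C)=O
F2 | step 3 | 8-(hydroxymethyl)-7-methoxyflavone | COc1ccc2c(=O)cc(-c3ccccc3)oc2c1CO
F3 | step 3 | 8-(bromomethyl)-7-methoxyflavone | COc1ccc2c(=O)cc(-c3ccccc3)oc2c1CBr
F4 | step 1 | 7-hydroxy-8-iodoflavone | O=c1cc(-c2ccccc2)oc2c(I)c(O)ccc12
F5 | step 1 | 8-iodo-7-methoxyflavone | COc1ccc2c(=O)cc(-c3ccccc3)oc2c1I
F6 | step 1 | (2,3-dimethoxybenzyl)zinc chloride | COc1cccc(C[Zn]Cl)c1OC
F7 | step 8 | 7-(trifluoroacetoxy)-8-[2,3-bis(trifluoroacetoxy)benzyl]flavone | O=C(Oc1ccc2c(=O)cc(-c3ccccc3)oc2c1Cc1cccc(OC(=O)C(F)(F)F)c1OC(=O)C(F)(F)F)C(F)(F)F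
F8 | step 8 | 5,7-bis(trifluoroacetoxy)-8-[2,3-bis(trifluoroacetoxy)benzyl]flavone | O=C(Oc1cc(OC(=O)C(F)(F)F)c2c(=O)cc(-c3ccccc3)oc2c1Cc1cccc(OC(=O)C(F)(F)F)c1OC(=O)C(F)(F)F)C(F)(F)F
A1 | alternative 1 | 2-iodo-3,5-dimethoxy-6-(2,3-dimethoxybenzyl)phenol | Oc1c(I)c(OC)cc(OC)c1Cc1cccc(OC)c1OC
A2 | alternative 1 | phenylacetylene | C#Cc1ccccc1
A3 | alternative 1 | 8-(2,3-dimethoxybenzyl)-5,7-dimethoxyflavone | O=c1cc(-c2ccccc2)oc2c(Cc3cccc(OC)c3OC)c(OC)cc(OC)c12
A4 | alternative 2 | 8-(2-hydroxybenzyl)-5,7-dimethoxyflavone | O=c1cc(-c2ccccc2)oc2c(Cc3ccccc3O)c(OC)cc(OC)c12
A5 | alternative 2 | 3-[(5,7-dimethoxy-4-oxo-2-phenyl-4H-chromen-8-yl)methyl]cyclohexa-3,5-diene-1,2-dione (ortho-quinone) | O=C1C(=O)C(Cc2c(OC)cc(OC)c3c(=O)cc(-c4ccccc4)oc23)=CC=C1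
A6 | alternative 2 | 8-(2,3-dihydroxybenzyl)-5,7-dimethoxyflavone | O=c1cc(-c2ccccc2)oc2c(Cc3cccc(O)c3O)c(OC)cc(OC)c12
A7 | alternative 3 | methyl 2-[1-(2,3-dimethoxyphenyl)-3-oxobutan-2-yl]-4-oxo-6-phenyl-4H-pyran-3-carboxylate (racemic) | COC(=O)c1c(C(Cc2cccc(OC)c2OC)C(C)=O)oc(-c2ccccc2)cc1=O
A8 | alternative 3 | 8-(2,3-dimethoxybenzyl)-5,7-dihydroxyflavone | O=c1cc(-c2ccccc2)oc2c(Cc3cccc(OC)c3OC)c(O)cc(O)c12
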